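The route opens ring D in the retro-aldol sense at the C1–C8a bond. Ring D is a 4-hydroxy-5,5-dimethylcyclopent-2-enone (carbinol C8a, enone carbons C3a and C3, carbonyl C2, quaternary C1). Cleaving C1–C8a gives a Z-ene-1,4-dione, which is the oxidised form of a 2-isopropylfuran fused to ring C. In one operation a peracid opens that furan and carbonate closes the isopropyl ketone enolate onto the ring C ketone, creating ring D, the C1–C8a bond and the C8a carbinol. The precursor is a cyclohepta[b]furan bearing the C4 methyl stereocentre, a C6 silyl ether and a C8 dioxolane that blocks the only other enolisation site. The pyranone rings A and B are attached afterwards.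

Key step: step 12

Remark on numbering: rings C and D carry azulene locants (C1 CMe2, C2 C=O, C3 =CH, C3a, C4 CHMe, C5, C6, C7, C8, C8a carbinol); the cyclohepta[b]furan intermediates share C4–C8a; ring A is the dimethylpyranone and ring B the dihydropyran.
Assumption: methyl 4-bromofuran-2-carboxylate is taken as the purchased bromofuran, because its ester carbon accepts both isopropyl methyl groups in one Grignard step.

Step 1
Reactants: 1 methyl 4-bromofuran-2-carboxylate
Product: 2 2-(4-bromofuran-2-yl)propan-2-ol
Conditions: MeMgBr (2.5 equiv), THF, 0 °C; then H2O (pH 7 buffer)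
Reagents that add atoms: methylmagnesium bromide, C[Mg]Br
Why: Double Grignard addition to the ester installs both methyl groups of the future isopropyl unit in one operation, and the furyl bromide does not exchange with MeMgBr at 0 °C.

Step 2
Reactants: 2 2-(4-bromofuran-2-yl)propan-2-ol
Product: 3 4-bromo-2-isopropylfuran
Conditions: Et3SiH (3 equiv), TFA (4 equiv), CH2Cl2, −40 to 0 °C
Reagents that add atoms: none
Why: Ionic hydrogenation, in which TFA ionises the tertiary furfuryl alcohol to a furan-stabilised carbocation that excess triethylsilane reduces by hydride transfer before it can alkylate a second, bromine-deactivated furan.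

Step 3
Reactants: 3 4-bromo-2-isopropylfuran
Product: 4 (5-isopropylfuran-3-yl)boronic acid
Conditions: B(OiPr)3 (1.3 equiv), then n-BuLi (1.1 equiv), THF/toluene, −78 °C; then 1 M HCl, 0 °C
Reagents that add atoms: triisopropyl borate, CC(C)OB(OC(C)C)OC(C)C; water, O
Why: Bromine–lithium exchange with in situ borate capture traps the 3-furyllithium at −78 °C before it can isomerise to the 2-lithio species, and mild acid hydrolysis releases the boronic acid.

Step 4
Reactants: 4 (5-isopropylfuran-3-yl)boronic acid; 5 ethyl crotonate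
Product: 6 ethyl (R)-3-(5-isopropylfuran-3-yl)butanoate
Conditions: [Rh(nbd)2]BF4 (1.5 mol%), (S)-BINAP (1.6 mol%), Et3N (1 equiv), 5 (2 equiv), dioxane/H2O (10:1), 30 °C
Reagents that add atoms: none
Why: Hayashi–Miyaura rhodium-catalysed asymmetric 1,4-addition, in which the (S)-BINAP complex (the ligand enantiomer that gives (R)-3-arylbutanoates from E-crotonates) forms the aryl–carbon bond and sets the R methyl-bearing centre that becomes C4, the low temperature limiting protodeboronation.

Step 5
Reactants: 6 ethyl (R)-3-(5-isopropylfuran-3-yl)butanoate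
Product: 7 (R)-3-(5-isopropylfuran-3-yl)butanoic acid
Conditions: LiOH (3 equiv), THF/MeOH/H2O, rt; then 1 M HCl to pH 4, 0 °C
Reagents that add atoms: lithium hydroxide, [Li+].[OH-]
Why: Plain ester saponification, safe because the stereocentre is β to the carboxyl group and cannot epimerise.

Step 6
Reactants: 7 (R)-3-(5-isopropylfuran-3-yl)butanoic acid; 8 Meldrum's acid
Product: 10 ethyl (R)-5-(5-isopropylfuran-3-yl)-3-oxohexanoate, via acyl Meldrum's acid 9 (not isolated)
Conditions: DCC (1.1 equiv), DMAP (1.2 equiv), CH2Cl2, 0 °C to rt; filter; then EtOH, 78 °C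
Reagents that add atoms: ethanol, CCO
Why: Meldrum's acid β-keto ester synthesis, in which carbodiimide C-acylation is followed by ethanolysis through an acylketene with loss of acetone and CO2, all under neutral conditions that the alkylfuran tolerates.

Step 7
Reactants: 10 ethyl (R)-5-(5-isopropylfuran-3-yl)-3-oxohexanoate
Product: 11 ethyl (3R,5R)-3-hydroxy-5-(5-isopropylfuran-3-yl)hexanoate
Conditions: RuCl2[(R)-BINAP] (0.5 mol%), H2 (10 atm), EtOH, 50 °C
Reagents that add atoms: none
Why: Noyori asymmetric hydrogenation of a β-keto ester, in which the ester-chelated ketone is reduced under catalyst control to the 3R carbinol (the sense (R)-BINAP gives with 3-oxoalkanoates) while the furan is left untouched.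

Step 8
Reactants: 11 ethyl (3R,5R)-3-hydroxy-5-(5-isopropylfuran-3-yl)hexanoate
Product: 12 ethyl (3R,5R)-3-(tert-butyldimethylsilyloxy)-5-(5-isopropylfuran-3-yl)hexanoate
Conditions: TBSCl (1.3 equiv), imidazole (2.5 equiv), DMF, rt
Reagents that add atoms: tert-butyldimethylsilyl chloride, CC(C)(C)[Si](C)(C)Cl
Why: Standard imidazole-promoted silylation of a secondary alcohol, which masks the future C6 oxygen through the acylation, peracid and carbonate steps.

Step 9
Reactants: 12 ethyl (3R,5R)-3-(tert-butyldimethylsilyloxy)-5-(5-isopropylfuran-3-yl)hexanoate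
Product: 13 (3R,5R)-3-(tert-butyldimethylsilyloxy)-5-(5-isopropylfuran-3-yl)hexanoic acid
Conditions: LiOH (2 equiv), THF/MeOH/H2O, 0 °C to rt; then 1 M HCl to pH 4–5, 0 °C
Reagents that add atoms: lithium hydroxide, [Li+].[OH-]
Why: Saponification with LiOH at or below room temperature cleaves the ethyl ester without β-elimination of the silyloxy group.

Step 10
Reactants: 13 (3R,5R)-3-(tert-butyldimethylsilyloxy)-5-(5-isopropylfuran-3-yl)hexanoic acid
Product: 15 (4R,6R)-6-(tert-butyldimethylsilyloxy)-2-isopropyl-4-methyl-4,5,6,7-tetrahydro-8H-cyclohepta[b]furan-8-one, via acid chloride 14 (not isolated)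
Conditions: 1-chloro-N,N,2-trimethylprop-1-en-1-amine (1.2 equiv), CH2Cl2, 0 °C; then SnCl4 (1.1 equiv), CH2Cl2 (0.01 M), −78 °C
Reagents that add atoms: none
Why: Intramolecular Friedel–Crafts acylation, in which the acid chloride made under neutral conditions attacks the only free and most nucleophilic α-position of the furan (next to the tether) and closes seven-membered ring C at a temperature the silyl ether survives.

Step 11
Reactants: 15 (4R,6R)-6-(tert-butyldimethylsilyloxy)-2-isopropyl-4-methyl-4,5,6,7-tetrahydro-8H-cyclohepta[b]furan-8-one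
Product: 16 (4'R,6'R)-6'-(tert-butyldimethylsilyloxy)-2'-isopropyl-4'-methyl-4',5',6',7'-tetrahydrospiro[1,3-dioxolane-2,8'-cyclohepta[b]furan]
Conditions: (TMSOCH2)2 (2 equiv), TMSOTf (5 mol%), CH2Cl2, −40 to 0 °C; pyridine quench
Reagents that add atoms: 1,2-bis(trimethylsilyloxy)ethane, C[Si](C)(C)OCCO[Si](C)(C)C
Why: Noyori ketalisation under aprotic conditions is driven by formation of hexamethyldisiloxane and converts the conjugated C8 ketone to its dioxolane without cleaving the silyl ether or exposing the furan to protic acid.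

Step 12
Reactants: 16 (4'R,6'R)-6'-(tert-butyldimethylsilyloxy)-2'-isopropyl-4'-methyl-4',5',6',7'-tetrahydrospiro[1,3-dioxolane-2,8'-cyclohepta[b]furan]
Product: 18 (4R,6R,8aR)-6-(tert-butyldimethylsilyloxy)-8a-hydroxy-1,1,4-trimethyl-4,5,6,7-tetrahydro-1H-spiro[azulene-8,2'-[1,3]dioxolan]-2(8aH)-one, via Z-enedione 17 (not isolated)
Conditions: m-CPBA (1.05 equiv), NaHCO3 (2 equiv), CH2Cl2, 0 °C; then MeOH, K2CO3 (1.5 equiv), 0 °C to rt
Reagents that add atoms: meta-chloroperoxybenzoic acid, OOC(=O)c1cccc(Cl)c1
Why: The peracid epoxidises the electron-rich furan and the epoxide collapses to the Z-ene-1,4-dione 17, whose cis geometry is inherited from the ring and whose two new carbonyls are C2 and C8a. Carbonate in methanol then enolises the only site with an α-hydrogen, the isopropyl methine (C8a is flanked by the C8 dioxolane and by sp2 C3a), and the enolate adds to the C8a ketone to form the C1–C8a bond; the closest known chemistry is the oxidative opening of 2,5-dialkylfurans to cis-enediones and their base-mediated aldol closure to 4-hydroxycyclopent-2-enones, a relative of the Piancatelli rearrangement. Ring D closes in the 5-(enolendo)-exo-trig mode, the same mode by which 1,4-diketones give cyclopentenones, and the Z-alkene holds the two termini within bonding distance. The new C8a stereocentre is controlled by the C4 methyl centre through the reversibility of the aldol: in the chair-like ring C the C8a hydroxyl is pseudo-axial, the epimer drawn keeps the C4 methyl pseudo-equatorial beside the small C3–H, and the other epimer would hold methyl and hydroxyl syn-diaxial across C3a. The step needs a single chemoselective oxidation (the furan is the only electron-rich π-system and the peracid is buffered and limited to 1.05 equiv), site-selective enolisation (secured by the dioxolane) and retention of the γ-acidic C4 centre (mild carbonate at low temperature, with the C6 silyloxy centre turning any C4 epimer into a separable diastereomer).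

Step 13
Reactants: 18 (4R,6R,8aR)-6-(tert-butyldimethylsilyloxy)-8a-hydroxy-1,1,4-trimethyl-4,5,6,7-tetrahydro-1H-spiro[azulene-8,2'-[1,3]dioxolan]-2(8aH)-one
Product: 19 (4R,6R,8aR)-6,8a-dihydroxy-1,1,4-trimethyl-4,5,6,7-tetrahydro-1H-spiro[azulene-8,2'-[1,3]dioxolan]-2(8aH)-one
Conditions: HF·pyridine, pyridine, THF, 0 °C to rt
Reagents that add atoms: none
Why: Fluoride-driven desilylation under buffered, weakly acidic conditions frees the C6 alcohol without retro-aldol opening of ring D or loss of the hindered dioxolane.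

Step 14
Reactants: 19 (4R,6R,8aR)-6,8a-dihydroxy-1,1,4-trimethyl-4,5,6,7-tetrahydro-1H-spiro[azulene-8,2'-[1,3]dioxolan]-2(8aH)-one
Product: 20 (4R,8aR)-8a-hydroxy-1,1,4-trimethyl-4,5-dihydro-1H-spiro[azulene-8,2'-[1,3]dioxolane]-2,6(7H,8aH)-dione
Conditions: Dess–Martin periodinane (1.3 equiv), NaHCO3, CH2Cl2, 0 °C to rt
Reagents that add atoms: none
Why: Dess–Martin oxidation converts the secondary C6 alcohol to the ketone under neutral conditions and cannot touch the tertiary C8a alcohol.

Step 15
Reactants: 20 (4R,8aR)-8a-hydroxy-1,1,4-trimethyl-4,5-dihydro-1H-spiro[azulene-8,2'-[1,3]dioxolane]-2,6(7H,8aH)-dione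
Product: 21 (4R,8aR)-5-[(dimethylamino)methyl]-8a-hydroxy-1,1,4-trimethyl-4,5-dihydro-1H-spiro[azulene-8,2'-[1,3]dioxolane]-2,6(7H,8aH)-dione (C5 epimers)
Conditions: LiN(iPr)2 (2.2 equiv), THF, −78 °C; then CH2=NMe2+ I− (1.5 equiv), −78 to 0 °C; H2O quench
Reagents that add atoms: N,N-dimethylmethyleneiminium iodide (Eschenmoser's salt), C=[N+](C)C.[I-]
Why: Mannich reaction of a kinetic lithium enolate with Eschenmoser's salt, in which the amide base, after forming the C8a alkoxide, removes a C5 proton and not the neopentyl C7 proton shielded by the spiro-dioxolane, the new C5 centre being erased in the next step.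

Step 16
Reactants: 21 (4R,8aR)-5-[(dimethylamino)methyl]-8a-hydroxy-1,1,4-trimethyl-4,5-dihydro-1H-spiro[azulene-8,2'-[1,3]dioxolane]-2,6(7H,8aH)-dione (C5 epimers); 22 4-hydroxy-5,6-dimethyl-2H-pyran-2-one
Product: 25 ring B hemiketal (4R,5R,6R,8aR) with the C8 dioxolane retained, via methiodide 23 (not isolated), via exo-methylene ketone 24 (not isolated)
Conditions: MeI (5 equiv), MeCN, rt; evaporate; then 22 (1.5 equiv), iPr2NEt (2.5 equiv), MeCN, 40 °C
Reagents that add atoms: none
Why: Quaternisation and E1cB loss of trimethylamine unveil the α-methylene ketone in the flask, the soft C3 carbon of the hydroxypyrone adds to it in a Michael reaction of the warfarin type, the adduct closes to the ring B hemiketal, and the epimerisable C5 centre should settle with the new CH2 trans to the C4 methyl (both pseudo-equatorial).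

Step 17
Reactants: 25 ring B hemiketal (4R,5R,6R,8aR) with the C8 dioxolane retained
Product: 26 ring B vinylogous ester (4R,5R,8aR) with C6=C7 conjugated to the C8 ketone
Conditions: TsOH·H2O (0.2 equiv), MeCN/H2O (50:1), 40 °C
Reagents that add atoms: water, O
Why: Acid-catalysed dehydration of the hemiketal toward C7 gives an enol ether that assists ionisation of the neighbouring dioxolane, so hydrolysis delivers the conjugated β-aryloxy enone as the thermodynamic sink with release of ethylene glycol, while C5 is kept or re-equilibrated to the trans arrangement.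

Step 18
Reactants: 26 ring B vinylogous ester (4R,5R,8aR) with C6=C7 conjugated to the C8 ketone
Product: 28 CNP0525404.1, via epoxide 27 (not isolated)
Conditions: DMDO (1.1 equiv), acetone, −20 to 0 °C; then H2O, NaOAc/AcOH buffer (pH 5), 0 °C to rt
Reagents that add atoms: dimethyldioxirane, CC1(C)OO1; water, O
Why: Epoxidation of an enol ether followed by hydrolytic opening at the acetal carbon (the glycal-epoxide type of α-hydroxylation), in which DMDO should attack C6=C7 on the face anti to the pseudo-axial C8a hydroxyl and so fix the C7 carbinol, and water opens the epoxide at C6 anti to the departing oxygen to give the trans-diaxial diol with a trans-fused, anomerically stabilised hemiketal that can also be reached by ring–chain equilibration.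

Compound list
1 | methyl 4-bromofuran-2-carboxylate | COC(=O)c1cc(Br)co1 | starting material
2 | 2-(4-bromofuran-2-yl)propan-2-ol | CC(C)(O)c1cc(Br)co1 | intermediate
3 | 4-bromo-2-isopropylfuran | CC(C)c1cc(Br)co1 | intermediate
4 | (5-isopropylfuran-3-yl)boronic acid | CC(C)c1cc(B(O)O)co1 | intermediate
5 | ethyl crotonate, ethyl (E)-but-2-enoate | CCOC(=O)/C=C/C | starting material
6 | ethyl (R)-3-(5-isopropylfuran-3-yl)butanoate | CCOC(=O)C[C@H](c1coc(C(C)C)c1)C | intermediate
7 | (R)-3-(5-isopropylfuran-3-yl)butanoic acid | OC(=O)C[C@H](c1coc(C(C)C)c1)C | intermediate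
8 | Meldrum's acid, 2,2-dimethyl-1,3-dioxane-4,6-dione | CC1(C)OC(=O)CC(=O)O1 | starting material
9 | acyl Meldrum's acid, 5-[(R)-1-hydroxy-3-(5-isopropylfuran-3-yl)butylidene]-2,2-dimethyl-1,3-dioxane-4,6-dione (not isolated) | CC1(C)OC(=O)C(=C(O)C[C@H](c2coc(C(C)C)c2)C)C(=O)O1 | intermediate
10 | ethyl (R)-5-(5-isopropylfuran-3-yl)-3-oxohexanoate | CCOC(=O)CC(=O)C[C@H](c1coc(C(C)C)c1)C | intermediate
11 | ethyl (3R,5R)-3-hydroxy-5-(5-isopropylfuran-3-yl)hexanoate | CCOC(=O)C[C@H](O)C[C@H](c1coc(C(C)C)c1)C | intermediate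
12 | ethyl (3R,5R)-3-(tert-butyldimethylsilyloxy)-5-(5-isopropylfuran-3-yl)hexanoate | CCOC(=O)C[C@H](O[Si](C)(C)C(C)(C)C)C[C@H](c1coc(C(C)C)c1)C | intermediate
13 | (3R,5R)-3-(tert-butyldimethylsilyloxy)-5-(5-isopropylfuran-3-yl)hexanoic acid | OC(=O)C[C@H](O[Si](C)(C)C(C)(C)C)C[C@H](c1coc(C(C)C)c1)C | intermediate
14 | (3R,5R)-3-(tert-butyldimethylsilyloxy)-5-(5-isopropylfuran-3-yl)hexanoyl chloride (not isolated) | ClC(=O)C[C@H](O[Si](C)(C)C(C)(C)C)C[C@H](c1coc(C(C)C)c1)C | intermediate
15 | (4R,6R)-6-(tert-butyldimethylsilyloxy)-2-isopropyl-4-methyl-4,5,6,7-tetrahydro-8H-cyclohepta[b]furan-8-one | CC(C)c1cc2c(o1)C(=O)C[C@H](O[Si](C)(C)C(C)(C)C)C[C@H]2C | intermediate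
16 | (4'R,6'R)-6'-(tert-butyldimethylsilyloxy)-2'-isopropyl-4'-methyl-4',5',6',7'-tetrahydrospiro[1,3-dioxolane-2,8'-cyclohepta[b]furan], the key-step precursor | CC(C)c1cc2c(o1)C3(OCCO3)C[C@H](O[Si](C)(C)C(C)(C)C)C[C@H]2C | intermediate
17 | Z-enedione: ring C ketone at C8a, exocyclic Z-alkene C3a=C3 carrying the isobutyryl group cis to C8a, C8 dioxolane, C6 OTBS, C4 methyl (not isolated) | CC(C)C(=O)/C=C1\C(=O)C2(OCCO2)C[C@H](O[Si](C)(C)C(C)(C)C)C[C@H]1C | intermediate
18 | (4R,6R,8aR)-6-(tert-butyldimethylsilyloxy)-8a-hydroxy-1,1,4-trimethyl-4,5,6,7-tetrahydro-1H-spiro[azulene-8,2'-[1,3]dioxolan]-2(8aH)-one, the key-step product | CC1(C)C(=O)C=C2[C@]1(O)C3(OCCO3)C[C@H](O[Si](C)(C)C(C)(C)C)C[C@H]2C | intermediate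
19 | (4R,6R,8aR)-6,8a-dihydroxy-1,1,4-trimethyl-4,5,6,7-tetrahydro-1H-spiro[azulene-8,2'-[1,3]dioxolan]-2(8aH)-one | CC1(C)C(=O)C=C2[C@]1(O)C3(OCCO3)C[C@H](O)C[C@H]2C | intermediate
20 | (4R,8aR)-8a-hydroxy-1,1,4-trimethyl-4,5-dihydro-1H-spiro[azulene-8,2'-[1,3]dioxolane]-2,6(7H,8aH)-dione | CC1(C)C(=O)C=C2[C@]1(O)C3(OCCO3)CC(=O)C[C@H]2C | intermediate
21 | (4R,8aR)-5-[(dimethylamino)methyl]-8a-hydroxy-1,1,4-trimethyl-4,5-dihydro-1H-spiro[azulene-8,2'-[1,3]dioxolane]-2,6(7H,8aH)-dione, C5 epimers | CC1(C)C(=O)C=C2[C@]1(O)C3(OCCO3)CC(=O)C(CN(C)C)[C@H]2C | intermediate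
22 | 4-hydroxy-5,6-dimethyl-2H-pyran-2-one | Cc1oc(=O)cc(O)c1C | starting material
23 | methiodide of 21, 5-(trimethylammoniomethyl) ketone iodide (not isolated) | CC1(C)C(=O)C=C2[C@]1(O)C3(OCCO3)CC(=O)C(C[N+](C)(C)C)[C@H]2C.[I-] | intermediate
24 | (4S,8aR)-8a-hydroxy-1,1,4-trimethyl-5-methylene-4,5-dihydro-1H-spiro[azulene-8,2'-[1,3]dioxolane]-2,6(7H,8aH)-dione (not isolated) | CC1(C)C(=O)C=C2[C@]1(O)C3(OCCO3)CC(=O)C(=C)[C@H]2C | intermediate
25 | ring B hemiketal (4R,5R,6R,8aR): ketone 20 with C5–CH2 bonded to pyranone C3 and C6 bearing OH and the pyranone C4 oxygen, C8 dioxolane retained | Cc1oc(=O)c2c(c1C)O[C@]1(O)CC4(OCCO4)[C@@]3(O)C(=CC(=O)C3(C)C)[C@H](C)[C@H]1C2 | intermediate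
26 | ring B vinylogous ester (4R,5R,8aR): the target lacking both the C6 and C7 hydroxyls, with a C6=C7 enol ether conjugated to the C8 ketone | Cc1oc(=O)c2c(c1C)OC1=CC(=O)[C@@]3(O)C(=CC(=O)C3(C)C)[C@H](C)[C@H]1C2 | intermediate
27 | 6,7-epoxide of 26 on the face syn to the C4 methyl and anti to the C8a hydroxyl (not isolated) | Cc1oc(=O)c2c(c1C)O[C@@]1(O4)[C@H]4C(=O)[C@@]3(O)C(=CC(=O)C3(C)C)[C@H](C)[C@H]1C2 | intermediate
28 | CNP0525404.1, (4R,5R,6S,7R,8aR) tetracycle: ring A 5,6-dimethylpyran-2-one, ring B hemiketal dihydropyran, ring C cycloheptanone with C7 hydroxyl, ring D 4-hydroxy-5,5-dimethylcyclopentenone | Cc1oc(=O)c2c(c1C)O[C@]1(O)[C@H](O)C(=O)[C@@]3(O)C(=CC(=O)C3(C)C)[C@H](C)[C@H]1C2 | target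

Total step count: 18.
Longest linear sequence: 18 steps (1 to 28); compounds 5, 8 and 22 are purchased and enter directly.

Steps most likely to fail

Step 12. The peracid may over-oxidise the enedione, carbonate may remove the γ-proton at C4 (epimerisation or dienolate chemistry), or the aldol equilibrium may not favour the drawn C8a epimer. The fallback separates the two events and replaces equilibration by kinetic control. Setting out from 16, the furan is photo-oxygenated (O2, tetraphenylporphyrin, visible light, CH2Cl2, −78 °C) to the furan endoperoxide F1, which Me2S reduces to the Z-enedione 17, now isolated under neutral conditions. 17 is then closed irreversibly at low temperature (LiN(SiMe3)2, THF, −78 °C, acetic acid quench at −78 °C), and the route is rejoined at 18.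

Step 15. The base may deprotonate C7 instead of C5, or the C8a alkoxide may sequester the C6 ketone as a transannular hemiketal so that enolisation stalls. The fallback makes the regiochemistry unambiguous by design. Setting out from 20, acid hydrolysis of the dioxolane (1 M HCl, THF, rt) gives the trione F2, in which C7 lies between two carbonyls and C5 is the only γ-methylene. Its trianion (LiN(iPr)2, 3.3 equiv, THF, −78 to 0 °C) reacts at the last-formed, most basic site, C5, with Eschenmoser's salt to give the Mannich base F3. Warming F3 with 22 (MeCN, 60 °C) expels dimethylamine to give the exo-methylene trione F4, which takes up the pyranone to give the open Michael adduct F5. TsOH·H2O then cyclodehydrates F5, and the route is rejoined at 26.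

Step 18. Oxygen may be delivered to the wrong face of C6=C7, or the oxidant may also attack the pyranone. The fallback brings the oxygen in with the opposite facial logic in two stages. Setting out from 26, NIS in aqueous MeCN (0 °C) gives the trans-iodohydrin F6, with iodine at C7 on the face the electrophile prefers and hydroxyl at C6. Ag2O (CH2Cl2, rt) then closes the C6 oxygen onto C7 with inversion, placing the epoxide on the other face. The route is rejoined at the epoxide 27, whose buffered hydrolysis as in step 18 gives 28.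

Further compounds
F1 | step 12 | 2,8a-endoperoxide of furan 16 (2,3,7-trioxabicyclo[2.2.1]hept-5-ene fused to ring C, bridgehead configuration undefined) | CC(C)C12C=C3[C@H](C)C[C@@H](O[Si](C)(C)C(C)(C)C)CC4(OCCO4)C3(O1)OO2
F2 | step 15 | (4R,8aR)-8a-hydroxy-1,1,4-trimethyl-4,5-dihydroazulene-2,6,8(1H,7H,8aH)-trione | CC1(C)C(=O)C=C2[C@]1(O)C(=O)CC(=O)C[C@H]2C
F3 | step 15 | (4R,8aR)-5-[(dimethylamino)methyl]-8a-hydroxy-1,1,4-trimethyl-4,5-dihydroazulene-2,6,8(1H,7H,8aH)-trione, C5 epimers | CC1(C)C(=O)C=C2[C@]1(O)C(=O)CC(=O)C(CN(C)C)[C@H]2C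
F4 | step 15 | (4S,8aR)-8a-hydroxy-1,1,4-trimethyl-5-methylene-4,5-dihydroazulene-2,6,8(1H,7H,8aH)-trione | CC1(C)C(=O)C=C2[C@]1(O)C(=O)CC(=O)C(=C)[C@H]2C
F5 | step 15 | open Michael adduct (4R,5R,8aR): trione F2 carrying at C5 a (4-hydroxy-5,6-dimethyl-2-oxo-2H-pyran-3-yl)methyl group | Cc1oc(=O)c(C[C@H]2C(=O)CC(=O)[C@@]3(O)C(=CC(=O)C3(C)C)[C@@H]2C)c(O)c1C
F6 | step 18 | trans-iodohydrin of 26: C7 iodide anti to the C4 methyl, C6 hemiketal hydroxyl syn to it | Cc1oc(=O)c2c(c1C)O[C@@]1(O)[C@@H](I)C(=O)[C@@]3(O)C(=CC(=O)C3(C)C)[C@H](C)[C@H]1C2
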